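The leftover solid substrate in Tuesday's flask read 12 % at 10.0 h and 0 % at 20.0 h, so I left this note for the next person at the bench with a solution in the flask.

| flask | solid substrate | temperature | remark | time |
|---|---|---|---|---|
| Tuesday's | 3 M | 40 °C | the very flask that is asked about, followed so far |  |
| Wednesday's | 3 M | 35 °C | run made earlier |  |
| flask | 3.0 M | 40 °C |  | 2.5 d |

| run | time / h | target / % | solid substrate / % |
|---|---|---|---|
| Tuesday's | 10.0 | 28 | 12 |
| Tuesday's | 20.0 | 40 | 0 |
| Tuesday's | 30.0 | 45 | 1 |
| Tuesday's | 40.0 | 44 | 1 |
| Tuesday's | 48.0 | 45 | 2 |
| Tuesday's | 60.0 | 46 | 1 |
| Wednesday's | 10.0 | 23 | 22 |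
| Wednesday's | 20.0 | 35 | 4 |
| Wednesday's | 30.0 | 44 | 0 |
| Wednesday's | 40.0 | 49 | 0 |
| Wednesday's | 48.0 | 47 | 1 |
| Wednesday's | 60.0 | 50 | 2 |

(standard deviation of a reading: 2 percentage points)

- a species is counted by the solid substrate in it: one target counts as two
- given per volume of solution although it is solid: solid substrate
- target taken out counts as made
- steps under discussion: 2 starting material <-> target; solid substrate <-> starting material
- at the start none of the solid substrate is in solution

- north: at 2.5 d take out 90 % of the target then present, then wait 20 h
- east: change nothing and wait 20 h more
- west: at 2.5 d raise the temperature by 10 K, then wait 20 h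

- target, in percent of the solid substrate first charged, at 2.5 d
- the remedy with the largest gain of target, or "none" below 2 percentage points (north / east / west / none)
- target present, with what was taken out counted in, in percent of the solid substrate first charged, after north
- target present, with what was taken out counted in, in percent of the solid substrate first charged, after east

From 30.0 h on, target in Tuesday's run averaged 45.0 %, and I read that flat stretch as equilibrium. Since one target counts as two, this meant c target 0.675 M beside c starting material 1.65 M. I carried c target divided by c starting material squared, the equilibrium constant, 0.248 L mol⁻¹.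

I expected the same 45.0 % in the flask at 2.5 d, and nothing from waiting. I warned against warming: Wednesday's run at 35 °C levelled at 48.7 %, higher than Tuesday's. Taking out 90 % of the target left 59.5 % of the charge in the flask, and 0.248 L mol⁻¹ returned 21.5 % as target, so my figure for north, if 20 h sufficed, was 62.0 %.

The forecast gave 45 % now, 45.2 % for east and 61 % for north, a little less than mine. It chose north and said “it is exothermic, so heating would lose target”.

The flask gave 45.1 % now, 45.1 % for east and 61.7 % for north; north gained 17 percentage points, and west lost 9.5 points.

    2 starting material ⇌ target (K = 0.250 L mol⁻¹, k = 0.0212 L mol⁻¹ h⁻¹, Ea = 80.0 kJ mol⁻¹, ΔH = −35.0 kJ mol⁻¹)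
    solid substrate ⇌ starting material, rate k2*(cs2 - [starting material]) while solid is left; crystals form when [starting material] > cs2 (solubility = 1.80 M, k = 1.78 h⁻¹)
    (constants at 40 °C)

In the flask, solid substrate stood at 0 % at 30.0 h, and target stood at 45.1 % at 60.0 h and 45.1 % at 600 h; the low solubility of starting material changed nothing in target at 2.5 d. For the neighbour flask charged with 1.2 M, 0.248 L mol⁻¹ put target at 29.5 %, less than this flask's 45.1 %. That neighbour flask gave 29.7 % target beside 70.3 % starting material at 60.0 h.

The runs were generated by integration for substances that don't exist, and the scatter is random.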